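- birch: substrate 10 mM; partner 0.70 equiv; the very flask that is asked about, followed so far
- flask: substrate 10 mM; partner 0.700 equiv; time 3.0 d

- birch (time / h: target / %, crystals / %): 3.00: 3, 0; 6.00: 4, 0; 15.0: 20, 2; 40.0: 46, 3

(readings scatter by 2 percentage points)

- what is said of target includes crystals
- crystals is a solid; its amount is given per volume of the solution

1. how much target and crystals together there is at 3.0 d, in percent of the substrate charged
2. concentration of target in solution at 3.0 d, in percent of saturation

The birch run stood at 46% target, crystals included, after 40.0 h, and the decision is whether to let it run on until 3.0 d or to stop it at that point. If substrate and partner pair one to one, partner at 0.70 equiv is the limiting reagent, and the reckoning made here takes the rate as second order in the two. Integrated, that rate says that the logarithm of substrate left over partner left, each as a fraction of its own charge, grows with time at a slope of k times the difference of the two charges. That difference is 3.00 mM, and the logarithm after 40.0 h is 0.454. This gives the pairing constant k, 3.79 /M/h. The reading at 15.0 h gives 2.52 /M/h, which is lower, so the readings point to a slow start and the later reading is the one carried, with its scatter of 2 percentage points.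

At 3.0 d the logarithm reaches 0.818, and solving for the sum gives 56.6%. That is a gain of 11 points over the last reading, against a scatter of 2 points, so this reckoning lets the flask run on to 3.0 d. The forecast gives 60%, which is higher than this reckoning, and 130% of saturation, holding that “the solution is supersaturated and crystal growth is slow”.

The flask gives 53.7% at 3.0 d, and its solution stands at 100% of saturation.

    2 substrate → homo dimer (k = 0.0350 /M/h)
    2 second intermediate → homo product (k = 0.450 /M/h)
    open intermediate + second intermediate → target (k = 5.30 /M/h)
    crystals ⇌ target, rate k4*(cs4 - [target]) while solid is left; crystals form when [target] > cs4 (solubility = 3.70 mM, k = 2.60 /h)
    partner → second intermediate (k = 3.00 /h)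
    partner + target → over-reaction product (k = 31.0 /M/h)
    substrate → open intermediate (k = 0.0900 /h)

The step to target joins open intermediate and second intermediate, one made from substrate, the other from partner. The neighbour flask is charged with 2.5 mM of substrate, with the same equivalents and time. With k unchanged, the logarithm there is 0.204, a quarter of the flask's, and the sum comes to 30.1%. The neighbour flask gives 31.9%, with open intermediate holding 67.8% and crystals at 0%.

The numbers in the tables were generated by integration on assumed constants; noise was put on by code.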